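**Assumptions.** The target is drawn as the free hydrogen sulfate. Aryl hydrogen sulfates are normally kept as salts, so the potassium salt 15 is taken as the storable form and the acid 16 is released from it cold in the last operation. 1-(Benzyloxy)-4-ethynylbenzene 4 is treated as commercially available.

## The problem

Kaempferol 7-O-sulfate 16 is a flat, achiral flavonol. Ring A is fused to the pyranone ring C, ring B (4-hydroxyphenyl) sits on C2, hydroxyls sit on C3, C5 and C4′, and O7 carries a sulfate monoester. There is no stereocentre, so nothing has to be set or relayed in space. The difficulty is to tell four oxygens apart and to sulfate O7 alone. The 5-OH is tied to the C4 carbonyl by a hydrogen bond and is the least reactive. The 7-OH and 4′-OH are the most acidic and react at similar rates, and the enolic 3-OH lies between. The aryl sulfate is the fragile group: protic and Lewis acids cleave it and every intermediate that carries it is a water-soluble salt, so it must come late and the last deprotection must be neutral. The pyranone also tolerates little hard nucleophile, because alkoxides open ring C at C2. The enabling feature is that carbonyl carbon C4 lies between C4a of ring A and the C3=C2 unit that bears ring B, with O1 on C8a next to C4a. Ring C can therefore be assembled from an ortho-iodophenol, carbon monoxide (as C4) and an arylalkyne (as C3 and C2). Because C5 and C8a both carry oxygen, the iodophenol can be a 2-iodoresorcinol with a mirror plane through C–I and O7. Either hydroxyl may close the ring, the other becomes the chelated 5-OH, and O7 is the one oxygen with a different group.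

## Retrosynthesis

**O7–S and the benzyl C–O bonds.** Acid 16 comes from its potassium salt 15, 15 from the tribenzyl sulfate salt 14 by hydrogenolysis, and 14 from phenol 13 by cutting O7–S. Sulfating before the last deprotection is preferred to sulfating a free polyphenol, because 13 has a single hydroxyl while a free flavonol offers two of similar reactivity. Benzyl ethers are preferred to esters or silyl ethers because their removal is neutral and reductive, conditions an aryl sulfate salt tolerates. The forward steps must stay non-acidic until the final protonation.

**The acetal on O7 and the benzyl on O3.** Phenol 13 is traced to acetal 12 (cut: the CH2–O7 bond of the methoxymethyl group), and 12 to flavonol 11 (cut: benzyl–O3). O7 needs a mask that differs from benzyl, is inert to carbonate and alkyl halide, and comes off without touching benzyl ethers. A bulky silyl ether would be easier to place selectively, but the 7-oxygen of a flavone is a good leaving group at silicon and two carbonate-mediated benzylations have to be passed, so silyl is set aside. The forward acetal cleavage must be mild enough to leave the chelation-activated 5-O-benzyl ether in place.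

**The C3–O bond.** Flavonol 11 comes from flavone 9 through its 2,3-epoxide 10. Ring C is made from a terminal alkyne, so C3 arrives as C–H and O3 has to be added afterwards. Epoxidation of C2=C3 and acid-induced isomerisation is the shortest way and, unlike C3 metalation, needs no strong base. It asks that the ring A phenol be capped, since a chelated 5-OH withdraws electron density from C2=C3 and is itself open to oxidation. Hence 9 is the 5-O-benzyl ether of 5-hydroxyflavone 8.

**Ring C.** Flavone 8 is cut at C4a–C4, C4–C3 and O1–C2, which gives iodoresorcinol 3, arylalkyne 4 and carbon monoxide 5. Routes through an ortho-hydroxyaryl ketone would need the three ring A hydroxyls differentiated by partial protection. This cut instead uses a symmetric ring A piece in which O7 is already unique, and it sets three bonds in one catalytic operation. The precursors are much simpler: 3 is a benzene with three oxygens and one iodine, 4 is bought and 5 is a gas. The forward reaction must favour carbonylative over direct alkyne coupling and six-ring over five-ring closure. The transient ynone 6 and enaminone 7 are not isolated.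

**C–I and the acetal C–O bond.** Iodide 3 is cut at C–I to resorcinol 2, and 2 at the acetal C–O bond to phloroglucinol 1. Acetal first and iodine second is preferred to the reverse order. Once iodine is in place a small alkylating agent cannot tell the three hydroxyls apart, whereas mono-alkylation of symmetric 1 is a statistical problem solved by an excess of the cheap triol. Iodination of a resorcinol under bicarbonate goes to the carbon between the two hydroxyls. Both forward steps ask for stoichiometric control.

## Roads not taken

**Alternative 1:** Ring A would be built instead of ring C.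
- **Cut:** the ring A bond next to the acyl-bearing carbon (C4a–C8a in flavone numbering), which unravels ring A to the open-chain triketo ester A1.
- **Forward key step:** Mg(OMe)2 folds A1 by Claisen attack of chain carbon C6 on the C1 ester, as chalcone synthase does, to give trihydroxychalcone A2.
- **Merits:** a biomimetic, metal-free ring closure that needs no pressure equipment and no protecting group on ring A.
- **Weak points:**
  - A1 is a poly-β-carbonyl compound that needs several enolate acylations to assemble.
  - A1 can lactonise to a pyranone or close in the aldol mode (C2 onto C7), which gives the wrong ring.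
  - A2 has three free ring A hydroxyls and nothing that marks O7.
  - A2 still needs Algar–Flynn–Oyamada oxidation to flavonol A3, a reaction that drifts toward aurones when the ketone ring carries a 6′-oxygen.
- **Comparison:** Alternative 1 is better on equipment. Against that, the chosen plan buys ring A as 1 in its final oxidation pattern and has O7 marked before the heterocycle exists.

**Alternative 2:** Ring C would be closed by acylation and fluoride displacement.
- **Cut:** C3–C4 and O1–C8a.
- **Forward key step:** the lithium enolate of α-benzyloxy ketone A4, made with LiN(SiMe3)2, is C-acylated by acid chloride A5. The enolate oxygen of the resulting diketone displaces an ortho fluorine to give difluorochromone A6.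
- **Merits:** O3 is in place from the start, the route is convergent, and the two ortho fluorines are equivalent, so ring closure has no regiochemical issue.
- **Weak points:**
  - A6 has fluorine where the target has O5 and O7, so two further displacements by oxygen nucleophiles are needed.
  - C5–F (ortho to the carbonyl) and C7–F (para) are both activated, and which reacts first depends on counter-ion and nucleophile, yet O7 must receive a group different from that on O5.
  - Alkoxides can also attack C2 and open ring C.
  - O-acylation of the enolate competes with C-acylation.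
- **Comparison:** Alternative 2 is better in that it needs no later oxidation at C3, which costs the chosen plan two steps (capping of O5 and epoxidation–isomerisation). Against that, the chosen plan has both ring A oxygens present from 1 and told apart by chelation, not by small differences in displacement rate. Overall step counts are similar.

**Alternative 3:** Ring A would be grown on a preformed pyranone.
- **Cut:** four ring A bonds (C8–C8a, C7–C8, C5–C6 and C4a–C5), on a pyranone that already bears ring B and the 3-benzyloxy group.
- **Forward key step:** irradiation of diazoketone A7 with silyloxyalkyne A8 (Danheiser benzannulation). Wolff rearrangement gives a vinylketene, (2+2) cycloaddition gives a cyclobutenone, and four-electron opening followed by six-electron closure and tautomerisation gives A9.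
- **Merits:** A9 has every oxygen in the right state: O3 and O4′ benzylated, O5 free and chelated, O7 as the only silyl ether. Desilylation, sulfation and hydrogenolysis would finish in three steps, and the mechanism fixes the regiochemistry.
- **Weak points:**
  - A7 needs about six steps from a hydroxypyranone (protection, side-chain oxidation, arylation next to the ring oxygen, diazoketone formation from the acid chloride and a diazoalkane).
  - 4-Pyranones rearrange under ultraviolet light, and this chromophore has to survive the photochemical Wolff step.
  - A8 is a sensitive reagent that itself needs several steps.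
- **Comparison:** Alternative 3 is clearly better after the key step, where the chosen plan needs six steps. The chosen plan sets against this a two-step access to 3, a bought alkyne, one catalytic step that forms three bonds, no diazo or photochemistry, and a total length that is no greater.

Key step: step 3

## Route

Step 1
Reactants: 1 phloroglucinol
Product: 2 5-(methoxymethoxy)benzene-1,3-diol
Conditions: 1 (3 equiv), MOMCl (1 equiv), i-Pr2NEt (1.1 equiv), DMF, 0 °C → rt
Reagents that add atoms: chloromethyl methyl ether, COCCl
Why: Methoxymethylation of a phenol (Williamson-type O-alkylation with an α-chloro ether); with the triol in threefold excess the mono-ether should dominate over the bis-ether, and unreacted 1 is removed with the aqueous washes.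

Step 2
Reactants: 2 5-(methoxymethoxy)benzene-1,3-diol
Product: 3 2-iodo-5-(methoxymethoxy)benzene-1,3-diol
Conditions: I2 (1.0 equiv), NaHCO3 (1.1 equiv), THF/H2O (1:1), 0 °C, dark
Reagents that add atoms: iodine, II
Why: Electrophilic aromatic iodination through the phenoxide; under bicarbonate, resorcinols are iodinated at the carbon flanked by both hydroxyls, and the other two ring positions are further shielded by the neighbouring acetal, so the symmetric iodide is expected; the acetal is stable at pH 8.

Step 3
Reactants: 3 2-iodo-5-(methoxymethoxy)benzene-1,3-diol; 4 1-(benzyloxy)-4-ethynylbenzene; 5 carbon monoxide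
Product: 8 2-[4-(benzyloxy)phenyl]-5-hydroxy-7-(methoxymethoxy)-4H-chromen-4-one, via aryl ynone 6 (not isolated), via enaminone 7 (not isolated)
Conditions: PdCl2(PPh3)2 (5 mol%), Et2NH (solvent), CO (20 bar), 120 °C, autoclave
Reagents that add atoms: carbon monoxide (compound 5), [C-]#[O+]
Why: This is a carbonylative Sonogashira-type coupling followed by amine-mediated cyclisation, the known palladium-catalysed route from 2-iodophenols, CO and terminal alkynes to flavones. Zerovalent palladium, formed from PdCl2(PPh3)2 in the amine, inserts into the C–I bond of 3, CO insertion gives an aroyl complex of divalent palladium, and amine-assisted coupling with 4 followed by reductive elimination gives ynone 6 (bonds C4a–C4 and C4–C3). Diethylamine adds to 6 to give enaminone 7, and a flanking phenol attacks the amine-bearing carbon and expels the amine (bond O1–C2), which closes ring C in the 6-endo mode by addition–elimination. No stereocentre is formed. Carbonylative coupling is favoured over direct coupling (which would lead to a benzofuran) by CO pressure and by the electron-rich aryl group, which migrates readily to CO. Flavone is favoured over aurone (5-exo) by the enaminone pathway, in which only the former alkyne carbon that bears ring B is electrophilic. Ring closure has no regiochemical issue because the two hydroxyls flanking iodine are equivalent by symmetry; the unused one becomes the chelated 5-OH. The acetal on O7 is inert to amine, CO and heat.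

Step 4
Reactants: 8 2-[4-(benzyloxy)phenyl]-5-hydroxy-7-(methoxymethoxy)-4H-chromen-4-one
Product: 9 5-(benzyloxy)-2-[4-(benzyloxy)phenyl]-7-(methoxymethoxy)-4H-chromen-4-one
Conditions: BnBr (1.5 equiv), K2CO3 (3 equiv), n-Bu4NI (cat.), DMF, 70 °C
Reagents that add atoms: benzyl bromide, BrCc1ccccc1
Why: Williamson etherification; the chelated 5-OH is the only hydroxyl, so heating with carbonate in DMF suffices, and the acetal and the flavone tolerate it; the cap removes the phenol that would deactivate C2=C3 toward the dioxirane and be open to oxidation.

Step 5
Reactants: 9 5-(benzyloxy)-2-[4-(benzyloxy)phenyl]-7-(methoxymethoxy)-4H-chromen-4-one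
Product: 11 5-(benzyloxy)-2-[4-(benzyloxy)phenyl]-3-hydroxy-7-(methoxymethoxy)-4H-chromen-4-one, via flavone 2,3-epoxide 10 (not isolated)
Conditions: DMDO (acetone solution, 3–4 equiv), CH2Cl2, 0 °C → rt; then p-TsOH·H2O (cat.), CH2Cl2, 0 °C
Reagents that add atoms: dimethyldioxirane, CC1(C)OO1
Why: Electrophilic epoxidation of the enol-ether double bond C2=C3 gives racemic epoxide 10, and acid-catalysed opening at the oxygen-stabilised C2 followed by loss of the C3 proton gives the 3-hydroxyflavone; this two-stage oxidation is established for flavones whose 5-, 7- and 4′-oxygens are alkylated, and the epoxide stereocentres vanish on aromatisation.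

Step 6
Reactants: 11 5-(benzyloxy)-2-[4-(benzyloxy)phenyl]-3-hydroxy-7-(methoxymethoxy)-4H-chromen-4-one
Product: 12 3,5-bis(benzyloxy)-2-[4-(benzyloxy)phenyl]-7-(methoxymethoxy)-4H-chromen-4-one
Conditions: BnBr (1.3 equiv), K2CO3 (2 equiv), DMF, rt
Reagents that add atoms: benzyl bromide, BrCc1ccccc1
Why: Williamson etherification of the acidic enolic 3-OH, the only free hydroxyl of 11; the acetal on O7 is untouched by carbonate.

Step 7
Reactants: 12 3,5-bis(benzyloxy)-2-[4-(benzyloxy)phenyl]-7-(methoxymethoxy)-4H-chromen-4-one
Product: 13 3,5-bis(benzyloxy)-2-[4-(benzyloxy)phenyl]-7-hydroxy-4H-chromen-4-one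
Conditions: HCl (1.25 M in MeOH), THF, 40 °C
Reagents that add atoms: none
Why: Acid-catalysed transacetalisation of the aryl methoxymethyl ether to methanol; the benzyl ethers on O3 and O4′ are inert, and mild anhydrous acid is chosen so that the chelation-activated 5-O-benzyl ether is kept.

Step 8
Reactants: 13 3,5-bis(benzyloxy)-2-[4-(benzyloxy)phenyl]-7-hydroxy-4H-chromen-4-one
Product: 14 potassium 3,5-bis(benzyloxy)-2-[4-(benzyloxy)phenyl]-4-oxo-4H-chromen-7-yl sulfate
Conditions: SO3·pyridine (5 equiv), pyridine, 40 °C; then aq. KHCO3
Reagents that add atoms: sulfur trioxide–pyridine complex, O=S(=O)([O-])[n+]1ccccc1; potassium hydrogen carbonate, [K+].OC(=O)[O-]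
Why: O-Sulfonation of a phenol with an amine–sulfur trioxide complex; 13 has a single free hydroxyl, so the site is unambiguous, and bicarbonate work-up gives the potassium salt, the form that is stable to handling and reversed-phase purification.

Step 9
Reactants: 14 potassium 3,5-bis(benzyloxy)-2-[4-(benzyloxy)phenyl]-4-oxo-4H-chromen-7-yl sulfate
Product: 16 3,5-dihydroxy-2-(4-hydroxyphenyl)-4-oxo-4H-chromen-7-yl hydrogen sulfate (kaempferol 7-O-sulfate), via potassium kaempferol 7-sulfate 15 (not isolated)
Conditions: H2 (1 atm), 10% Pd/C, MeOH/THF, rt; filter; then HCl (1.0 equiv, in MeOH), 0 °C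
Reagents that add atoms: none
Why: Hydrogenolysis of aryl benzyl ethers over palladium in neutral medium should leave the aryl sulfate salt and the pyranone double bond untouched; one equivalent of HCl at 0 °C then protonates the sulfate, with KCl separating from methanol.

## Compound list

1 | phloroglucinol (benzene-1,3,5-triol) | Oc1cc(O)cc(O)c1 | starting material
2 | 5-(methoxymethoxy)benzene-1,3-diol | COCOc1cc(O)cc(O)c1 | intermediate
3 | 2-iodo-5-(methoxymethoxy)benzene-1,3-diol | COCOc1cc(O)c(I)c(O)c1 | intermediate
4 | 1-(benzyloxy)-4-ethynylbenzene | C#Cc1ccc(OCc2ccccc2)cc1 | starting material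
5 | carbon monoxide | [C-]#[O+] | starting material
6 | 3-[4-(benzyloxy)phenyl]-1-[2,6-dihydroxy-4-(methoxymethoxy)phenyl]prop-2-yn-1-one | COCOc1cc(O)c(C(=O)C#Cc2ccc(OCc3ccccc3)cc2)c(O)c1 | intermediate (not isolated)
7 | (E)-3-[4-(benzyloxy)phenyl]-3-(diethylamino)-1-[2,6-dihydroxy-4-(methoxymethoxy)phenyl]prop-2-en-1-one (drawn as the E isomer; the geometry is lost on cyclisation) | CCN(CC)/C(c1ccc(OCc2ccccc2)cc1)=C/C(=O)c1c(O)cc(OCOC)cc1O | intermediate (not isolated)
8 | 2-[4-(benzyloxy)phenyl]-5-hydroxy-7-(methoxymethoxy)-4H-chromen-4-one | O=c1cc(-c2ccc(OCc3ccccc3)cc2)oc2cc(OCOC)cc(O)c12 | intermediate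
9 | 5-(benzyloxy)-2-[4-(benzyloxy)phenyl]-7-(methoxymethoxy)-4H-chromen-4-one | O=c1cc(-c2ccc(OCc3ccccc3)cc2)oc2cc(OCOC)cc(OCc3ccccc3)c12 | intermediate
10 | 5-(benzyloxy)-2-[4-(benzyloxy)phenyl]-2,3-epoxy-7-(methoxymethoxy)-2,3-dihydro-4H-chromen-4-one (racemic, cis-fused; one enantiomer drawn) | O=C1[C@@H]2O[C@]2(c2ccc(OCc3ccccc3)cc2)Oc2cc(OCOC)cc(OCc3ccccc3)c12 | intermediate (not isolated)
11 | 5-(benzyloxy)-2-[4-(benzyloxy)phenyl]-3-hydroxy-7-(methoxymethoxy)-4H-chromen-4-one | O=c1c(O)c(-c2ccc(OCc3ccccc3)cc2)oc2cc(OCOC)cc(OCc3ccccc3)c12 | intermediate
12 | 3,5-bis(benzyloxy)-2-[4-(benzyloxy)phenyl]-7-(methoxymethoxy)-4H-chromen-4-one | O=c1c(OCc2ccccc2)c(-c2ccc(OCc3ccccc3)cc2)oc2cc(OCOC)cc(OCc3ccccc3)c12 | intermediate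
13 | 3,5-bis(benzyloxy)-2-[4-(benzyloxy)phenyl]-7-hydroxy-4H-chromen-4-one | O=c1c(OCc2ccccc2)c(-c2ccc(OCc3ccccc3)cc2)oc2cc(O)cc(OCc3ccccc3)c12 | intermediate
14 | potassium 3,5-bis(benzyloxy)-2-[4-(benzyloxy)phenyl]-4-oxo-4H-chromen-7-yl sulfate | O=c1c(OCc2ccccc2)c(-c2ccc(OCc3ccccc3)cc2)oc2cc(OS(=O)(=O)[O-])cc(OCc3ccccc3)c12.[K+] | intermediate
15 | potassium 3,5-dihydroxy-2-(4-hydroxyphenyl)-4-oxo-4H-chromen-7-yl sulfate | O=c1c(O)c(-c2ccc(O)cc2)oc2cc(OS(=O)(=O)[O-])cc(O)c12.[K+] | intermediate (not isolated)
16 | 3,5-dihydroxy-2-(4-hydroxyphenyl)-4-oxo-4H-chromen-7-yl hydrogen sulfate (kaempferol 7-O-sulfate) | O=c1c(O)c(-c2ccc(O)cc2)oc2cc(OS(=O)(=O)O)cc(O)c12 | target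

## Step count and least certain steps

Total step count: 9. Longest linear sequence: 9 steps, from 1 to 16 (4 and 5 enter in step 3).

**Step 3 (key step).** The ring of 3 is very electron-rich and carries two phenoxides under the reaction conditions. The likely failure is that the aroyl palladium complex is captured by diethylamine (amide formation) or that iodine is lost reductively before the alkyne couples.
Fallback, from 3 back to 8: 3 is acetylated (Ac2O, pyridine) to 2-iodo-5-(methoxymethoxy)-1,3-phenylene diacetate F1. F1 is then submitted with 4 and 5 to the low-pressure carbonylative annulation established for ortho-iodophenol acetates (PdCl2(PPh3)2, thiourea, dppp, Et2NH, DBU, CO at 1 atm, 40 °C). The acetates make oxidative addition easier and keep phenoxide off palladium. The amine cleaves them in the flask, so ring closure and release of the 5-OH give 8.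

**Step 5.** Epoxidation of the electron-poor C2=C3 bond may be slow. Prolonged exposure to excess dioxirane then allows oxidation at the benzylic C–H bonds of the benzyl ethers, and the acid used for isomerisation may start to cleave the acetal.
Fallback, from 9 back to 11: C3 of 9 is lithiated with LiN(iPr)2 in THF at −78 °C and trapped with B(OMe)3. This gives dimethyl {5-(benzyloxy)-2-[4-(benzyloxy)phenyl]-7-(methoxymethoxy)-4-oxo-4H-chromen-3-yl}boronate F4, which is oxidised with H2O2 in acetic acid to 11. This is the known metalation–boration–oxidation route to flavonols.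

**Step 2.** All three ring C–H positions of 2 are activated by three oxygens, so iodination may also go to a carbon flanked by hydroxyl and acetal, or proceed twice.
Fallback, from 1 back to 8: phloroglucinol 1 is iodinated first (I2, NaHCO3, THF/H2O), where only one mono-iodide is possible, to 2-iodobenzene-1,3,5-triol F2. F2 is taken with 4 and 5 through the carbonylative annulation to 2-[4-(benzyloxy)phenyl]-5,7-dihydroxy-4H-chromen-4-one F3. The non-chelated, more acidic 7-OH of F3 is then methoxymethylated selectively (MOMCl, i-Pr2NEt, CH2Cl2/DMF, 0 °C) to give 8.

**Step 7.** The 5-O-benzyl ether is activated by the neighbouring carbonyl and may be cleaved together with the acetal, giving a mixture.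
Fallback, from 12 back to 15: the loss is made deliberate. Concentrated HCl in acetic acid at 60 °C cleaves both the acetal and the 5-O-benzyl ether and gives 3-(benzyloxy)-2-[4-(benzyloxy)phenyl]-5,7-dihydroxy-4H-chromen-4-one F5. Sulfation (SO3·pyridine, pyridine, then KHCO3) takes only the non-chelated 7-OH and gives potassium 3-(benzyloxy)-2-[4-(benzyloxy)phenyl]-5-hydroxy-4-oxo-4H-chromen-7-yl sulfate F6. Hydrogenolysis over Pd/C then returns to the route at 15.

## Further compounds

F1 | step 3 | 2-iodo-5-(methoxymethoxy)-1,3-phenylene diacetate | COCOc1cc(OC(C)=O)c(I)c(OC(C)=O)c1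
F2 | step 2 | 2-iodobenzene-1,3,5-triol | Oc1cc(O)c(I)c(O)c1
F3 | step 2 | 2-[4-(benzyloxy)phenyl]-5,7-dihydroxy-4H-chromen-4-one | O=c1cc(-c2ccc(OCc3ccccc3)cc2)oc2cc(O)cc(O)c12
F4 | step 5 | dimethyl {5-(benzyloxy)-2-[4-(benzyloxy)phenyl]-7-(methoxymethoxy)-4-oxo-4H-chromen-3-yl}boronate | COB(OC)c1c(-c2ccc(OCc3ccccc3)cc2)oc2cc(OCOC)cc(OCc3ccccc3)c2c1=O
F5 | step 7 | 3-(benzyloxy)-2-[4-(benzyloxy)phenyl]-5,7-dihydroxy-4H-chromen-4-one | O=c1c(OCc2ccccc2)c(-c2ccc(OCc3ccccc3)cc2)oc2cc(O)cc(O)c12
F6 | step 7 | potassium 3-(benzyloxy)-2-[4-(benzyloxy)phenyl]-5-hydroxy-4-oxo-4H-chromen-7-yl sulfate | O=c1c(OCc2ccccc2)c(-c2ccc(OCc3ccccc3)cc2)oc2cc(OS(=O)(=O)[O-])cc(O)c12.[K+]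
A1 | alternative 1 | methyl (E)-9-[4-(benzyloxy)phenyl]-3,5,7-trioxonon-8-enoate | COC(=O)CC(=O)CC(=O)CC(=O)/C=C/c1ccc(OCc2ccccc2)cc1
A2 | alternative 1 | (E)-3-[4-(benzyloxy)phenyl]-1-(2,4,6-trihydroxyphenyl)prop-2-en-1-one | O=C(/C=C/c1ccc(OCc2ccccc2)cc1)c1c(O)cc(O)cc1O
A3 | alternative 1 | 2-[4-(benzyloxy)phenyl]-3,5,7-trihydroxy-4H-chromen-4-one | O=c1c(O)c(-c2ccc(OCc3ccccc3)cc2)oc2cc(O)cc(O)c12
A4 | alternative 2 | 2-(benzyloxy)-1-[4-(benzyloxy)phenyl]ethan-1-one | O=C(COCc1ccccc1)c1ccc(OCc2ccccc2)cc1
A5 | alternative 2 | 2,4,6-trifluorobenzoyl chloride | O=C(Cl)c1c(F)cc(F)cc1F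
A6 | alternative 2 | 3-(benzyloxy)-2-[4-(benzyloxy)phenyl]-5,7-difluoro-4H-chromen-4-one | O=c1c(OCc2ccccc2)c(-c2ccc(OCc3ccccc3)cc2)oc2cc(F)cc(F)c12
A7 | alternative 3 | 5-(benzyloxy)-6-[4-(benzyloxy)phenyl]-2-(2-diazoacetyl)-4H-pyran-4-one | [N-]=[N+]=CC(=O)c1cc(=O)c(OCc2ccccc2)c(-c2ccc(OCc3ccccc3)cc2)o1
A8 | alternative 3 | (ethynyloxy)triisopropylsilane | C#CO[Si](C(C)C)(C(C)C)C(C)C
A9 | alternative 3 | 3-(benzyloxy)-2-[4-(benzyloxy)phenyl]-5-hydroxy-7-(triisopropylsilyloxy)-4H-chromen-4-one | O=c1c(OCc2ccccc2)c(-c2ccc(OCc3ccccc3)cc2)oc2cc(O[Si](C(C)C)(C(C)C)C(C)C)cc(O)c12
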